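## Structural features

The target is a germacranolide: a ten-membered carbocycle (C1–C10) fused through C6 and C7 to a butenolide. The tetrasubstituted C7=C11 alkene belongs to both rings and the lactone oxygen sits on C6. The carbocycle carries a C1 ketone next to the C10 methine with its C14 methyl, a cis-4,5-epoxide (C3 and C6 on the same side of the oxirane, C15 methyl on C4) and the tiglate on C8; C11 carries the acetoxymethyl carbon C13. Read from the SMILES string, the configuration is 4R,5S,6S,8S,10R. C4, C5 and C6 are contiguous, C8 is separated from C6 only by the trigonal C7, and C10 stands alone, α to the ketone and therefore epimerisable. The fragile groups are four: the trisubstituted epoxide (opened by acid, and by base through vinylogous deprotonation at C6–H and β-elimination), the primary allylic acetate (able to ionise or to shift to a free O8), the (E)-tiglate and C10. The real difficulty is the medium ring: it must be closed late, with all of this in place, without transannular chemistry and with control of C10. The key step exploits two features: the C1(=O)–C10H(CH3) unit, which is the Markovnikov adduct of a C1 aldehyde C–H across a C10=C14 vinyl group, and the C8 oxygen, which is homoallylic to that vinyl group and can hold rhodium. The open-chain precursor 21 and the cyclised product 22 drawn below carry the same descriptors at C4, C5, C6 and C8 as the target, so no structural correction was needed.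

## Logic of the disconnections

**25 to 22 and 23.** The C8–O acyl bond is cut. The tiglate is the easiest group to introduce and to lose, and removing it uncovers the hydroxyl that the ring closure needs as a ligand; the unsaturated ester then never meets a rhodium hydride. The forward acylation must work on a hindered allylic secondary alcohol without moving the acetate from O13 to O8 and without base strong enough to touch C6–H or C10–H.

**22 to 21.** The C1–C10 bond is cut together with the C14–H bond, turning the ketone and its α-methyl methine into an aldehyde and a vinyl group. This is the only ring bond whose formation needs no leaving group, no redox adjustment and no protecting group, and it opens the ring to a chain that already holds four of the five stereocentres. The forward step must add the aldehyde C–H in the branched sense, close a ten-membered rather than an eleven-membered ring, and set 10R. For this, 21 is designed with the C8 hydroxyl free as the one good donor beside the vinyl group, with C13 as the weakly coordinating acetate, and with no silyl ether or other donor that could compete for the metal.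

**21 to 20.** No skeletal bond is cut; the C1 aldehyde is taken back to a primary alcohol. The γ,δ-epoxy aldehyde is the most fragile function of the chain, because acid would let its oxygen open the tertiary epoxide carbon. It is therefore released last, by a neutral oxidation and not by an acetal hydrolysis. The demand is chemoselective oxidation of a primary alcohol beside the secondary C8 carbinol.

**20 to 18 and 19.** The C8–C9 bond is cut. Allylation of a C8 aldehyde brings in C9, C10, C14 and the C8 stereocentre in one step, delivers the hydroxyl unprotected, and postpones the terminal alkene until all electrophilic chemistry at C11 is finished. The forward step needs catalyst control of the aldehyde face, since the nearest stereocentre, C6, lies in the plane of the butenolide.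

**18 to 17 to 16.** The C8 aldehyde goes back to the allylic primary alcohol, and the hydroxyls at C8 and C1 go back to silyl ethers (O–Si bonds cut). One deprotection frees both, and the two primary alcohols are then told apart by oxidation chemistry (the allylic one first, the saturated one later) instead of by orthogonal protecting groups. The demand is a desilylation that spares the epoxide and does not let the acetate wander to O8.

**16 to 15 to 14 to 13.** The acetate O–acyl bond, then the C11–C13 bond, then the carbon–iodine bond at C11 (back to carbon–silicon) are cut. C13 is the one carbon the butenolide assembly cannot deliver, because its position is needed for the silicon that steers that assembly. The gain is a butenolide made in one operation. The demand is ipso-substitution of an electron-poor vinylsilane and cross-coupling of an sp3 stannane, both on a molecule that at this point has no other alkene.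

**13 to 7 and 9 (with carbon dioxide).** The C6–C7 bond, the C11–C12 bond and the lactone O–C12 bond are cut, so the butenolide falls apart into an aldehyde, an alkyne and CO2. The ring, its tetrasubstituted alkene and C6 then arise together from two small pieces. The demand is regiochemistry (carbon–carbon bond formation at the alkyne carbon remote from silicon) and Felkin–Anh addition to the α,β-epoxy aldehyde to give 6S.

**9 to 8.** An O–Si bond is cut; the protection is needed only because the titanium reagent is generated with a Grignard reagent.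

**7 to 6 to 5.** The aldehyde is taken back to the alcohol and both epoxide C–O bonds are cut. The allylic alcohol directs an asymmetric epoxidation, and its Z geometry is what places C3 and C6 on the same side of the oxirane. The demand is the 2S,3R sense on a Z-trisubstituted allylic alcohol and an oxidation that does not open the epoxide.

**5 to 4 to 3 to 1.** The acetate O–acyl bond and the O–Si bond are cut, and the terminal isopropylidene alkene is restored at C1. This leads to a commercial terpene ester that already holds C1–C6, C15 and the Z alkene. The demand is ozonolysis at the distal alkene only.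

## Other disconnections considered

**Alternative 1:** The C1–C2 bond is cut and C1 is joined to C6, giving the cyclohexanone-fused butenolide iodide A1.
- Forward step: Bu3SnH/AIBN would generate the primary C2 radical, which would add to the C1 carbonyl through a six-membered transition state. The alkoxy radical would cleave C1–C6, and the C6 radical would be reduced to give A2.
- In its favour: the radical conditions are neutral and tolerate the acetate and the lactone; C13 is already present; the Z alkene is fixed by the cyclic transition state. C8 and C10 would be set on a six-membered ring, where conformational control is dependable; on control of C10 this plan is the equal or the better of the chosen one.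
- Against it here: the fragmentation leaves a C6 radical that is allylic twice over and α to oxygen, so hydrogen could be delivered to C6, C4 or C11 and the C6 configuration would not be controlled. Direct reduction of the primary radical and hydrogen shifts would compete. A1 has a fully substituted, oxygenated C6 that is hard to assemble, and epoxidation and the silyl-to-tiglate exchange would still remain. Tin is used in stoichiometric amount.
- Comparison: on mechanism, the ring-expansion class is known and is the equal of the chosen plan in precedent for the ring size. On structure, it gives up control of C6, which the chosen plan fixes early. On step economy, it is longer.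

**Alternative 2:** The C2–C3 bond is cut and the ring oxygen is joined to C1 and C5, giving the 2-methylene oxocane A3.
- Forward step: heating A3 would effect the Claisen shift (C2–C3 formed, O–C5 broken) and give the ketone A4.
- In its favour: the step needs no reagent and no catalyst, and C6, C8 and C10 are all in place before the ring expands. On control of C10 and on freedom from metal-centred side reactions it is the better of the two plans.
- Against it here: A3 is itself a medium ring (an eight-membered lactone followed by methylenation with Cp2TiMe2). The Z geometry of the new alkene would depend on the C5 configuration and on chair against boat. A4 is a dihydrofuran, so allylic oxidation at C12 in preference to C6, epoxidation, and differentiation of two silyl ethers into acetate and tiglate would all follow.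
- Comparison: on mechanism, it is well understood and predictable. On structure, it postpones the oxidation level of C12 and the epoxide, which the chosen plan has in place before the ring is closed. On step economy, it is clearly longer.

Key step: step 15

Assumption: the facial sense of (S)-TRIP in step 13 is taken from the accepted model for alkenyl aldehydes; if it proves reversed, the antipodal catalyst is used and nothing else changes. The ligand enantiomer matched with the 8S carbinol in step 15 is chosen by trial.

Step 1
Reactants: 1 neryl acetate [(2Z)-3,7-dimethylocta-2,6-dien-1-yl acetate]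
Product: 3 (2Z)-6-hydroxy-3-methylhex-2-en-1-yl acetate, via aldehyde 2 (not isolated)
Conditions: O3 (1 equiv, Sudan Red 7B end point), CH2Cl2/MeOH, −78 °C; then NaBH4, −78 → 0 °C
Reagents that add atoms: ozone, [O-][O+]=O
Why: Chemoselective ozonolysis with reductive work-up: the distal trisubstituted alkene is more electron-rich than the alkene carrying the allylic acetate and is cleaved first, and NaBH4 reduces the aldehyde 2 to the alcohol without touching the ester. No stereocentre is formed and the Z alkene is kept.

Step 2
Reactants: 3 (2Z)-6-hydroxy-3-methylhex-2-en-1-yl acetate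
Product: 4 (2Z)-6-[(tert-butyldimethylsilyl)oxy]-3-methylhex-2-en-1-yl acetate
Conditions: TBSCl, imidazole, CH2Cl2, 0 °C → rt
Reagents that add atoms: tert-butyldimethylsilyl chloride, CC(C)(C)[Si](C)(C)Cl
Why: Standard silylation of a primary alcohol; the TBS ether survives every step up to step 11.

Step 3
Reactants: 4 (2Z)-6-[(tert-butyldimethylsilyl)oxy]-3-methylhex-2-en-1-yl acetate
Product: 5 (2Z)-6-[(tert-butyldimethylsilyl)oxy]-3-methylhex-2-en-1-ol
Conditions: K2CO3 (0.2 equiv), MeOH, 0 °C → rt
Reagents that add atoms: none
Why: Base-catalysed transesterification (methanolysis) removes the acetate; the silyl ether and the Z alkene are inert.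

Step 4
Reactants: 5 (2Z)-6-[(tert-butyldimethylsilyl)oxy]-3-methylhex-2-en-1-ol
Product: 6 [(2S,3R)-3-{3-[(tert-butyldimethylsilyl)oxy]propyl}-3-methyloxiran-2-yl]methanol
Conditions: Ti(OiPr)4 (10 mol%), L-(+)-diethyl tartrate (12 mol%), tBuOOH, 4 Å MS, CH2Cl2, −20 °C
Reagents that add atoms: tert-butyl hydroperoxide, CC(C)(C)OO
Why: Sharpless asymmetric epoxidation: with L-(+)-diethyl tartrate a Z-3-methyl allylic alcohol of the nerol type is epoxidised to the (2S,3R)-epoxy alcohol. This fixes C5 (S) and C4 (R) of the target and, through the Z alkene, the cis relationship of C3 and C6 on the oxirane.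

Step 5
Reactants: 6 [(2S,3R)-3-{3-[(tert-butyldimethylsilyl)oxy]propyl}-3-methyloxiran-2-yl]methanol
Product: 7 (2R,3R)-3-{3-[(tert-butyldimethylsilyl)oxy]propyl}-3-methyloxirane-2-carbaldehyde
Conditions: Dess–Martin periodinane, pyridine, CH2Cl2, 0 °C → rt
Reagents that add atoms: none
Why: Dess–Martin oxidation under pyridine buffer gives the α,β-epoxy aldehyde without acid; the descriptor at C2 changes only because of the priority rules. The aldehyde is used at once.

Step 6
Reactants: 8 3-(trimethylsilyl)prop-2-yn-1-ol
Product: 9 tert-butyldimethyl{[3-(trimethylsilyl)prop-2-yn-1-yl]oxy}silane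
Conditions: TBSCl, imidazole, CH2Cl2, 0 °C → rt
Reagents that add atoms: tert-butyldimethylsilyl chloride, CC(C)(C)[Si](C)(C)Cl
Why: Standard silylation; protection is needed because the titanium reagent of step 7 is generated with a Grignard reagent.

Step 7
Reactants: 9 tert-butyldimethyl{[3-(trimethylsilyl)prop-2-yn-1-yl]oxy}silane, 7 (2R,3R)-3-{3-[(tert-butyldimethylsilyl)oxy]propyl}-3-methyloxirane-2-carbaldehyde
Product: 13 (5S)-4-{[(tert-butyldimethylsilyl)oxy]methyl}-5-[(2S,3R)-3-{3-[(tert-butyldimethylsilyl)oxy]propyl}-3-methyloxiran-2-yl]-3-(trimethylsilyl)furan-2(5H)-one, via titanacyclopropene 10 (not isolated), via oxatitanacyclopentene 11 (not isolated), via hydroxy acid 12 (not isolated)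
Conditions: 9, Ti(OiPr)4, iPrMgCl (2 equiv per Ti), Et2O, −78 → −50 °C; then 7, −78 → −40 °C; then CO2 (1 atm), −40 → 0 °C; aq. citric acid
Reagents that add atoms: carbon dioxide, O=C=O
Why: Titanium-mediated alkyne–aldehyde–CO2 coupling: Ti(OiPr)4/2 iPrMgCl (a Kulinkovich-type low-valent titanium alkoxide) forms the titanacyclopropene 10, the aldehyde inserts at the alkyne carbon remote from silicon to give 11, CO2 inserts into the remaining vinyl–titanium bond and the hydroxy acid 12 lactonises on acidic work-up. C6 is set by Felkin–Anh addition anti to the epoxide C–O bond at a weakly Lewis-acidic, non-chelating titanium alkoxide, which gives the required 6S (anti) arrangement.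

Step 8
Reactants: 13 (5S)-4-{[(tert-butyldimethylsilyl)oxy]methyl}-5-[(2S,3R)-3-{3-[(tert-butyldimethylsilyl)oxy]propyl}-3-methyloxiran-2-yl]-3-(trimethylsilyl)furan-2(5H)-one
Product: 14 (5S)-4-{[(tert-butyldimethylsilyl)oxy]methyl}-3-iodo-5-[(2S,3R)-3-{3-[(tert-butyldimethylsilyl)oxy]propyl}-3-methyloxiran-2-yl]furan-2(5H)-one
Conditions: ICl (1.1 equiv), CH2Cl2, −78 → 0 °C, dark; aq. Na2S2O3
Reagents that add atoms: iodine monochloride, ClI
Why: Electrophilic ipso-iododesilylation of a vinylsilane: iodine attacks the silicon-bearing carbon and Me3SiCl is lost from the β-silyl cation. The substrate contains no other alkene, which is why this step precedes the allylation.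

Step 9
Reactants: 14 (5S)-4-{[(tert-butyldimethylsilyl)oxy]methyl}-3-iodo-5-[(2S,3R)-3-{3-[(tert-butyldimethylsilyl)oxy]propyl}-3-methyloxiran-2-yl]furan-2(5H)-one
Product: 15 (5S)-4-{[(tert-butyldimethylsilyl)oxy]methyl}-3-(hydroxymethyl)-5-[(2S,3R)-3-{3-[(tert-butyldimethylsilyl)oxy]propyl}-3-methyloxiran-2-yl]furan-2(5H)-one
Conditions: Bu3SnCH2OH, Pd(PPh3)4 (5 mol%), 1,4-dioxane, 80 °C
Reagents that add atoms: (tributylstannyl)methanol, OC[Sn](CCCC)(CCCC)CCCC
Why: Stille cross-coupling of an α-iodo enoate with (tributylstannyl)methanol transfers the hydroxymethyl group (C13) under neutral conditions that spare the epoxide and the silyl ethers.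

Step 10
Reactants: 15 (5S)-4-{[(tert-butyldimethylsilyl)oxy]methyl}-3-(hydroxymethyl)-5-[(2S,3R)-3-{3-[(tert-butyldimethylsilyl)oxy]propyl}-3-methyloxiran-2-yl]furan-2(5H)-one
Product: 16 [(5S)-4-{[(tert-butyldimethylsilyl)oxy]methyl}-5-[(2S,3R)-3-{3-[(tert-butyldimethylsilyl)oxy]propyl}-3-methyloxiran-2-yl]-2-oxo-2,5-dihydrofuran-3-yl]methyl acetate
Conditions: Ac2O, pyridine, DMAP (cat.), CH2Cl2, 0 °C
Reagents that add atoms: acetic anhydride, CC(=O)OC(C)=O
Why: Acylation of the primary allylic alcohol; it is done while O8 and O1 are still silylated so that only O13 is acetylated.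

Step 11
Reactants: 16 [(5S)-4-{[(tert-butyldimethylsilyl)oxy]methyl}-5-[(2S,3R)-3-{3-[(tert-butyldimethylsilyl)oxy]propyl}-3-methyloxiran-2-yl]-2-oxo-2,5-dihydrofuran-3-yl]methyl acetate
Product: 17 [(5S)-4-(hydroxymethyl)-5-[(2S,3R)-3-(3-hydroxypropyl)-3-methyloxiran-2-yl]-2-oxo-2,5-dihydrofuran-3-yl]methyl acetate
Conditions: HF·pyridine, pyridine, THF, 0 °C → rt
Reagents that add atoms: none
Why: Fluoride-mediated desilylation with pyridine-buffered HF·pyridine frees both primary alcohols. The medium is not basic enough to deprotonate C6–H or to move the acetate to O8, and not acidic enough to open the epoxide.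

Step 12
Reactants: 17 [(5S)-4-(hydroxymethyl)-5-[(2S,3R)-3-(3-hydroxypropyl)-3-methyloxiran-2-yl]-2-oxo-2,5-dihydrofuran-3-yl]methyl acetate
Product: 18 [(5S)-4-formyl-5-[(2S,3R)-3-(3-hydroxypropyl)-3-methyloxiran-2-yl]-2-oxo-2,5-dihydrofuran-3-yl]methyl acetate
Conditions: activated MnO2 (excess), CH2Cl2, rt
Reagents that add atoms: none
Why: MnO2 oxidises allylic alcohols selectively, so only the C8 alcohol on the butenolide becomes the aldehyde and the saturated C1 alcohol is kept.

Step 13
Reactants: 18 [(5S)-4-formyl-5-[(2S,3R)-3-(3-hydroxypropyl)-3-methyloxiran-2-yl]-2-oxo-2,5-dihydrofuran-3-yl]methyl acetate, 19 allylboronic acid pinacol ester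
Product: 20 [(5S)-4-[(1S)-1-hydroxybut-3-en-1-yl]-5-[(2S,3R)-3-(3-hydroxypropyl)-3-methyloxiran-2-yl]-2-oxo-2,5-dihydrofuran-3-yl]methyl acetate
Conditions: 19, (S)-TRIP [(S)-3,3′-bis(2,4,6-triisopropylphenyl)-1,1′-binaphthyl-2,2′-diyl hydrogen phosphate] (5 mol%), 4 Å MS, toluene, −30 °C
Reagents that add atoms: none
Why: Chiral phosphoric acid-catalysed allylboration through a closed chair transition state; (S)-TRIP should direct the allyl group to the Si face of the alkenyl aldehyde and give the 8S carbinol under catalyst control, the nearest stereocentre (C6) lying in the plane of the butenolide. The C8 hydroxyl is obtained free, as the key step requires.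

Step 14
Reactants: 20 [(5S)-4-[(1S)-1-hydroxybut-3-en-1-yl]-5-[(2S,3R)-3-(3-hydroxypropyl)-3-methyloxiran-2-yl]-2-oxo-2,5-dihydrofuran-3-yl]methyl acetate
Product: 21 [(5S)-4-[(1S)-1-hydroxybut-3-en-1-yl]-5-[(2S,3R)-3-methyl-3-(3-oxopropyl)oxiran-2-yl]-2-oxo-2,5-dihydrofuran-3-yl]methyl acetate
Conditions: TEMPO (10 mol%), PhI(OAc)2, CH2Cl2, rt
Reagents that add atoms: none
Why: TEMPO/PhI(OAc)2 oxidation is selective for primary over secondary alcohols and runs without added acid or base, so the γ,δ-epoxy aldehyde is released last and under neutral conditions.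

Step 15
Reactants: 21 [(5S)-4-[(1S)-1-hydroxybut-3-en-1-yl]-5-[(2S,3R)-3-methyl-3-(3-oxopropyl)oxiran-2-yl]-2-oxo-2,5-dihydrofuran-3-yl]methyl acetate
Product: 22 (4R,5S,6S,8S,10R)-13-acetoxy-4,5-epoxy-8-hydroxy-1-oxogermacr-7(11)-en-12,6-olide (8-O-destigloyl target)
Conditions: [Rh(cod)2]BF4 (10 mol%), DTBM-SEGPHOS (11 mol%, antipode giving the 10R product), H2 activation then argon, 1,2-dichloroethane, 60 °C, 21 added over 12 h to 0.002 M
Reagents that add atoms: none
Why: Proposed new method: monovalent rhodium, bound to the C8 hydroxyl and the vinyl group of 21, should add oxidatively to the aldehyde C–H to give a trivalent acyl rhodium hydride, deliver the hydride to C14 and close the ring by C1–C10 reductive elimination. The closest known reaction types are heteroatom-directed, branched-selective intermolecular alkene hydroacylation with cationic rhodium bisphosphines and intramolecular hydroacylation to five- to eight-membered ketones; a ten-membered carbocycle has not been closed this way. The ring is closed in the exo sense (10-exo-trig) at the internal alkene carbon, from an eleven-membered acyl(alkyl)rhodacycle braced by the O8–Rh bond. The new C10 centre is set in the hydride insertion by the chiral bisphosphine, which selects the alkene face; the 8S carbinol is the second control element, so ligand antipode and C8 must be matched. Branched regiochemistry is needed and should follow from the five-membered O8–Rh–C10 chelate being preferred to the six-membered chelate of the linear alkyl. Decarbonylation is countered by the O8/alkene chelate and the weakly donating epoxide oxygen, which keep the acyl hydride coordinatively saturated, and oligomerisation by slow addition at high dilution. No atom is lost.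

Step 16
Reactants: 22 (4R,5S,6S,8S,10R)-13-acetoxy-4,5-epoxy-8-hydroxy-1-oxogermacr-7(11)-en-12,6-olide, 23 tiglic acid
Product: 25 CNP0229937.1, (4R,5S,6S,8S,10R)-13-acetoxy-4,5-epoxy-1-oxo-8-[(2E)-2-methylbut-2-enoyloxy]germacr-7(11)-en-12,6-olide, via mixed anhydride 24 (not isolated)
Conditions: 23, 2,4,6-trichlorobenzoyl chloride, Et3N, toluene, rt; then 22, DMAP (cat.), 0 °C → rt
Reagents that add atoms: none
Why: Yamaguchi esterification: tiglic acid is activated as the mixed anhydride 24 and DMAP transfers the acyl group to the hindered C8 hydroxyl; the E geometry of the tiglate is the stable one. Low temperature and a short reaction time are chosen to keep the C13 acetate from migrating to O8.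

## Compound list

1 | neryl acetate, (2Z)-3,7-dimethylocta-2,6-dien-1-yl acetate | CC(C)=CCC/C(C)=C\COC(C)=O | starting material
2 | (2Z)-3-methyl-6-oxohex-2-en-1-yl acetate | O=CCC/C(C)=C\COC(C)=O | intermediate
3 | (2Z)-6-hydroxy-3-methylhex-2-en-1-yl acetate | OCCC/C(C)=C\COC(C)=O | intermediate
4 | (2Z)-6-[(tert-butyldimethylsilyl)oxy]-3-methylhex-2-en-1-yl acetate | CC(C)(C)[Si](C)(C)OCCC/C(C)=C\COC(C)=O | intermediate
5 | (2Z)-6-[(tert-butyldimethylsilyl)oxy]-3-methylhex-2-en-1-ol | CC(C)(C)[Si](C)(C)OCCC/C(C)=C\CO | intermediate
6 | [(2S,3R)-3-{3-[(tert-butyldimethylsilyl)oxy]propyl}-3-methyloxiran-2-yl]methanol | OC[C@@H]1O[C@]1(C)CCCO[Si](C)(C)C(C)(C)C | intermediate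
7 | (2R,3R)-3-{3-[(tert-butyldimethylsilyl)oxy]propyl}-3-methyloxirane-2-carbaldehyde | O=C[C@@H]1O[C@]1(C)CCCO[Si](C)(C)C(C)(C)C | intermediate
8 | 3-(trimethylsilyl)prop-2-yn-1-ol | C[Si](C)(C)C#CCO | starting material
9 | tert-butyldimethyl{[3-(trimethylsilyl)prop-2-yn-1-yl]oxy}silane | C[Si](C)(C)C#CCO[Si](C)(C)C(C)(C)C | intermediate
10 | diisopropoxytitanium complex of alkyne 9 (titanacyclopropene) | CC(C)O[Ti]1(OC(C)C)C(CO[Si](C)(C)C(C)(C)C)=C1[Si](C)(C)C | intermediate
11 | 2,2-diisopropoxy-1-oxa-2-titanacyclopent-3-ene from 10 and 7 (titanium on O6 and on C11) | CC(C)O[Ti]1(OC(C)C)O[C@H]([C@@H]2O[C@]2(C)CCCO[Si](C)(C)C(C)(C)C)C(CO[Si](C)(C)C(C)(C)C)=C1[Si](C)(C)C | intermediate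
12 | (2E,4S)-3-{[(tert-butyldimethylsilyl)oxy]methyl}-4-hydroxy-4-[(2S,3R)-3-{3-[(tert-butyldimethylsilyl)oxy]propyl}-3-methyloxiran-2-yl]-2-(trimethylsilyl)but-2-enoic acid (carboxyl cis to the carbinol carbon) | OC(=O)/C([Si](C)(C)C)=C(/CO[Si](C)(C)C(C)(C)C)[C@H](O)[C@@H]1O[C@]1(C)CCCO[Si](C)(C)C(C)(C)C | intermediate
13 | (5S)-4-{[(tert-butyldimethylsilyl)oxy]methyl}-5-[(2S,3R)-3-{3-[(tert-butyldimethylsilyl)oxy]propyl}-3-methyloxiran-2-yl]-3-(trimethylsilyl)furan-2(5H)-one | CC(C)(C)[Si](C)(C)OCC1=C([Si](C)(C)C)C(=O)O[C@@H]1[C@@H]1O[C@]1(C)CCCO[Si](C)(C)C(C)(C)C | intermediate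
14 | (5S)-4-{[(tert-butyldimethylsilyl)oxy]methyl}-3-iodo-5-[(2S,3R)-3-{3-[(tert-butyldimethylsilyl)oxy]propyl}-3-methyloxiran-2-yl]furan-2(5H)-one | IC1=C(CO[Si](C)(C)C(C)(C)C)[C@@H]([C@@H]2O[C@]2(C)CCCO[Si](C)(C)C(C)(C)C)OC1=O | intermediate
15 | (5S)-4-{[(tert-butyldimethylsilyl)oxy]methyl}-3-(hydroxymethyl)-5-[(2S,3R)-3-{3-[(tert-butyldimethylsilyl)oxy]propyl}-3-methyloxiran-2-yl]furan-2(5H)-one | CC(C)(C)[Si](C)(C)OCC1=C(CO)C(=O)O[C@@H]1[C@@H]1O[C@]1(C)CCCO[Si](C)(C)C(C)(C)C | intermediate
16 | [(5S)-4-{[(tert-butyldimethylsilyl)oxy]methyl}-5-[(2S,3R)-3-{3-[(tert-butyldimethylsilyl)oxy]propyl}-3-methyloxiran-2-yl]-2-oxo-2,5-dihydrofuran-3-yl]methyl acetate | CC(C)(C)[Si](C)(C)OCC1=C(COC(C)=O)C(=O)O[C@@H]1[C@@H]1O[C@]1(C)CCCO[Si](C)(C)C(C)(C)C | intermediate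
17 | [(5S)-4-(hydroxymethyl)-5-[(2S,3R)-3-(3-hydroxypropyl)-3-methyloxiran-2-yl]-2-oxo-2,5-dihydrofuran-3-yl]methyl acetate | OCC1=C(COC(C)=O)C(=O)O[C@@H]1[C@@H]1O[C@]1(C)CCCO | intermediate
18 | [(5S)-4-formyl-5-[(2S,3R)-3-(3-hydroxypropyl)-3-methyloxiran-2-yl]-2-oxo-2,5-dihydrofuran-3-yl]methyl acetate | O=CC1=C(COC(C)=O)C(=O)O[C@@H]1[C@@H]1O[C@]1(C)CCCO | intermediate
19 | allylboronic acid pinacol ester | C=CCB1OC(C)(C)C(C)(C)O1 | starting material
20 | [(5S)-4-[(1S)-1-hydroxybut-3-en-1-yl]-5-[(2S,3R)-3-(3-hydroxypropyl)-3-methyloxiran-2-yl]-2-oxo-2,5-dihydrofuran-3-yl]methyl acetate | C=CC[C@H](O)C1=C(COC(C)=O)C(=O)O[C@@H]1[C@@H]1O[C@]1(C)CCCO | intermediate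
21 | [(5S)-4-[(1S)-1-hydroxybut-3-en-1-yl]-5-[(2S,3R)-3-methyl-3-(3-oxopropyl)oxiran-2-yl]-2-oxo-2,5-dihydrofuran-3-yl]methyl acetate (hydroacylation precursor) | C=CC[C@H](O)C1=C(COC(C)=O)C(=O)O[C@@H]1[C@@H]1O[C@]1(C)CCC=O | intermediate
22 | (4R,5S,6S,8S,10R)-13-acetoxy-4,5-epoxy-8-hydroxy-1-oxogermacr-7(11)-en-12,6-olide (8-O-destigloyl target) | O[C@H]1C[C@@H](C)C(=O)CC[C@@]2(C)O[C@H]2[C@H]2OC(=O)C(COC(C)=O)=C12 | intermediate
23 | tiglic acid, (2E)-2-methylbut-2-enoic acid | C/C=C(\C)C(=O)O | starting material
24 | (2E)-2-methylbut-2-enoic 2,4,6-trichlorobenzoic anhydride | C/C=C(\C)C(=O)OC(=O)c1c(Cl)cc(Cl)cc1Cl | intermediate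
25 | CNP0229937.1, (4R,5S,6S,8S,10R)-13-acetoxy-4,5-epoxy-1-oxo-8-[(2E)-2-methylbut-2-enoyloxy]germacr-7(11)-en-12,6-olide | C/C=C(\C)C(=O)O[C@H]1C[C@@H](C)C(=O)CC[C@@]2(C)O[C@H]2[C@H]2OC(=O)C(COC(C)=O)=C12 | target

## Step count and least certain steps

Total: 16 steps. Longest linear sequence: 15 steps (1 to 25; step 6 is the one-step side branch).

**Step 15 (key step, Proposed new method).** What may go wrong:
- decarbonylation of the acyl rhodium hydride, which also ties the metal up as a carbonyl complex;
- hydride insertion in the linear sense, which would close an eleven-membered ring;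
- migration of the terminal alkene into the chain by reversible hydride insertion;
- intermolecular hydroacylation, that is, oligomerisation;
- oxidation at C8 by β-hydride elimination from an O8-bound rhodium alkoxide;
- ionisation of the allylic acetate by the low-valent metal.

Fallback with known chemistry, setting out from 18 and coming back at 22: asymmetric 2-bromoallylboration of 18 (2-bromoallylboronic acid pinacol ester, (S)-TRIP) would give the bromoallyl carbinol F1. TEMPO/PhI(OAc)2 would oxidise its primary alcohol to the aldehyde F2, and TESCl/imidazole would cover the C8 hydroxyl as the silyl ether F3. An intramolecular Nozaki–Hiyama–Kishi reaction (CrCl2, cat. NiCl2, DMSO/THF, high dilution) would then form the C1–C10 bond and give the exo-methylene carbinol F4 as C1 epimers. Dess–Martin periodinane would give the enone F5. Conjugate reduction with [(Ph3P)CuH]6 and protonation of the enolate from the outer face of the ring would give the 10-methyl ketone F6; C10 is the weak point of this detour. HF·pyridine would finally free the C8 hydroxyl to give 22.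

**Step 7.** What may go wrong: slow insertion of CO2 into the hindered, silicon-bearing vinyl–titanium bond; β-elimination of the propargylic silyloxy group from the titanacyclopropene; insufficient Felkin–Anh control at C6.

Fallback, setting out from 7 and 9 and coming back at 13: the coupling is run as before, but the oxatitanacycle is quenched with I2, a much less demanding reaction of the vinyl–titanium bond, to give the iodo(silyl)alkenyl carbinol F7. PdCl2(PPh3)2, CO (1 atm) and Et3N in THF would then close the butenolide by carbonylative lactonisation to 13.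

**Step 8.** What may go wrong: sluggish ipso-substitution, because the lactone carbonyl deactivates the vinylsilane; opening of the epoxide by the Lewis-acidic interhalogen.

Fallback, setting out from 13 and coming back at 14: iBu2AlH at −78 °C would reduce the lactone to the lactol F8, which removes the deactivating carbonyl. N-Iodosuccinimide in MeCN would then replace silicon by iodine with retention to give the iodo lactol F9, and TEMPO/PhI(OAc)2 would re-oxidise the lactol to 14.

**Step 13.** What may go wrong: poor facial selectivity if the catalyst and the existing centres are mismatched; slow addition to a hindered, tetrasubstituted alkenyl aldehyde, allowing the uncatalysed background reaction to erode selectivity.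

Fallback, setting out from 18 and coming back at 20: uncatalysed allylboration with 19 (toluene, rt) would give 20 together with its C8 epimer F10. MnO2 would oxidise the mixture at the allylic secondary carbinol only, to the ketone F11. Corey–Bakshi–Shibata reduction with catecholborane and the (R)-methyl oxazaborolidine at −78 °C would then set 8S by reduction instead of by carbon–carbon bond formation and return 20.

## Further compounds

F1 | step 15 | [(5S)-4-[(1S)-3-bromo-1-hydroxybut-3-en-1-yl]-5-[(2S,3R)-3-(3-hydroxypropyl)-3-methyloxiran-2-yl]-2-oxo-2,5-dihydrofuran-3-yl]methyl acetate | C=C(Br)C[C@H](O)C1=C(COC(C)=O)C(=O)O[C@@H]1[C@@H]1O[C@]1(C)CCCO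
F2 | step 15 | [(5S)-4-[(1S)-3-bromo-1-hydroxybut-3-en-1-yl]-5-[(2S,3R)-3-methyl-3-(3-oxopropyl)oxiran-2-yl]-2-oxo-2,5-dihydrofuran-3-yl]methyl acetate | C=C(Br)C[C@H](O)C1=C(COC(C)=O)C(=O)O[C@@H]1[C@@H]1O[C@]1(C)CCC=O
F3 | step 15 | [(5S)-4-[(1S)-3-bromo-1-(triethylsilyloxy)but-3-en-1-yl]-5-[(2S,3R)-3-methyl-3-(3-oxopropyl)oxiran-2-yl]-2-oxo-2,5-dihydrofuran-3-yl]methyl acetate | C=C(Br)C[C@H](O[Si](CC)(CC)CC)C1=C(COC(C)=O)C(=O)O[C@@H]1[C@@H]1O[C@]1(C)CCC=O
F4 | step 15 | (4R,5S,6S,8S)-13-acetoxy-4,5-epoxy-1-hydroxy-8-(triethylsilyloxy)germacra-7(11),10(14)-dien-12,6-olide (C1 epimers) | CC[Si](CC)(CC)O[C@H]1CC(=C)C(O)CC[C@@]2(C)O[C@H]2[C@H]2OC(=O)C(COC(C)=O)=C12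
F5 | step 15 | (4R,5S,6S,8S)-13-acetoxy-4,5-epoxy-1-oxo-8-(triethylsilyloxy)germacra-7(11),10(14)-dien-12,6-olide | CC[Si](CC)(CC)O[C@H]1CC(=C)C(=O)CC[C@@]2(C)O[C@H]2[C@H]2OC(=O)C(COC(C)=O)=C12
F6 | step 15 | (4R,5S,6S,8S,10R)-13-acetoxy-4,5-epoxy-1-oxo-8-(triethylsilyloxy)germacr-7(11)-en-12,6-olide | CC[Si](CC)(CC)O[C@H]1C[C@@H](C)C(=O)CC[C@@]2(C)O[C@H]2[C@H]2OC(=O)C(COC(C)=O)=C12
F7 | step 7 | (1S,2Z)-2-{[(tert-butyldimethylsilyl)oxy]methyl}-1-[(2S,3R)-3-{3-[(tert-butyldimethylsilyl)oxy]propyl}-3-methyloxiran-2-yl]-3-iodo-3-(trimethylsilyl)prop-2-en-1-ol (iodine cis to the carbinol carbon) | I/C(=C(/CO[Si](C)(C)C(C)(C)C)[C@H](O)[C@@H]1O[C@]1(C)CCCO[Si](C)(C)C(C)(C)C)[Si](C)(C)C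
F8 | step 8 | (5S)-4-{[(tert-butyldimethylsilyl)oxy]methyl}-5-[(2S,3R)-3-{3-[(tert-butyldimethylsilyl)oxy]propyl}-3-methyloxiran-2-yl]-3-(trimethylsilyl)-2,5-dihydrofuran-2-ol (anomers) | CC(C)(C)[Si](C)(C)OCC1=C([Si](C)(C)C)C(O)O[C@@H]1[C@@H]1O[C@]1(C)CCCO[Si](C)(C)C(C)(C)C
F9 | step 8 | (5S)-4-{[(tert-butyldimethylsilyl)oxy]methyl}-3-iodo-5-[(2S,3R)-3-{3-[(tert-butyldimethylsilyl)oxy]propyl}-3-methyloxiran-2-yl]-2,5-dihydrofuran-2-ol (anomers) | OC1O[C@H]([C@@H]2O[C@]2(C)CCCO[Si](C)(C)C(C)(C)C)C(CO[Si](C)(C)C(C)(C)C)=C1I
F10 | step 13 | [(5S)-4-[(1R)-1-hydroxybut-3-en-1-yl]-5-[(2S,3R)-3-(3-hydroxypropyl)-3-methyloxiran-2-yl]-2-oxo-2,5-dihydrofuran-3-yl]methyl acetate (C8 epimer of 20) | C=CC[C@@H](O)C1=C(COC(C)=O)C(=O)O[C@@H]1[C@@H]1O[C@]1(C)CCCO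
F11 | step 13 | [(5S)-4-(but-3-enoyl)-5-[(2S,3R)-3-(3-hydroxypropyl)-3-methyloxiran-2-yl]-2-oxo-2,5-dihydrofuran-3-yl]methyl acetate | C=CCC(=O)C1=C(COC(C)=O)C(=O)O[C@@H]1[C@@H]1O[C@]1(C)CCCO
A1 | alternative 1 | [4-[(tert-butyldimethylsilyl)oxy]-7a-[(1Z)-4-iodo-2-methylbut-1-en-1-yl]-6-methyl-2,7-dioxo-2,4,5,6,7,7a-hexahydro-1-benzofuran-3-yl]methyl acetate (one C7a epimer drawn; the centre is lost in the step) | ICC/C(C)=C\[C@]12OC(=O)C(COC(C)=O)=C1[C@@H](O[Si](C)(C)C(C)(C)C)C[C@@H](C)C2=O
A2 | alternative 1 | ten-membered (4Z)-ene keto butenolide, 8-O-TBS, 13-OAc | CC(C)(C)[Si](C)(C)O[C@H]1C[C@@H](C)C(=O)CC/C(C)=C\[C@H]2OC(=O)C(COC(C)=O)=C12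
A3 | alternative 2 | 3-methyl-2-methylidene-8-(prop-1-en-2-yl)oxocane fused at its C6–C7 bond to a 3-(silyloxymethyl)-2,5-dihydrofuran, 5-O-TBS (one C8 epimer of the oxocane drawn) | C=C1O[C@@H](C(C)=C)[C@H]2OCC(CO[Si](C)(C)C(C)(C)C)=C2[C@@H](O[Si](C)(C)C(C)(C)C)C[C@H]1C
A4 | alternative 2 | ten-membered (4Z)-ene ketone fused to the 2,5-dihydrofuran, bis-TBS | CC(C)(C)[Si](C)(C)O[C@H]1C[C@@H](C)C(=O)CC/C(C)=C\[C@H]2OCC(CO[Si](C)(C)C(C)(C)C)=C12
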